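**Plan**
- Digriseophene A is symmetric about its CH2 bridge and has no stereocentre, so every operation is run twice on one molecule and no stereocontrol is needed.
- Retrosynthesis: first, in each ring B, the bond between the ketone-bearing carbon and the CH3-bearing carbon is cut (aldol), which unrolls each ring B into a 1-aryl-octane-1,3,5,7-tetraone arm. Then the two ArC(=O)–CH2 bonds are cut (Claisen) to a bridged diester and a C7 triketone. Last, the two aryl–CH2 bonds of the bridge are cut to formaldehyde and a phloroglucinol carboxylate.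
- Enabling feature: going round ring B from the ketone-bearing carbon one meets C–O, C–H, C–O, C–H, C–CH3. This acetate-derived (orsellinate) pattern maps atom for atom onto C2 to C7 of the tetraone chain. Ring A places two oxygen substituents beside the ketone carbon (C1), which shuts off the rival folding.
- Forward: ring A is bought, the bridge is made first, the two chains are attached, both rings B close in one flask, and three steps then set the OMe/OH pattern and remove all benzyl groups.

Key step: step 5

Remark: the triketone used in step 4 is taken as a bought compound and is distilled just before use, because it condenses with itself on storage.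

**Step 1**
Reactants: 1 methyl 2,4,6-trihydroxybenzoate
Product: 2 methyl 2,6-dihydroxy-4-methoxybenzoate
Conditions: Me2SO4 (1.05 equiv), K2CO3 (1.1 equiv), acetone, rt
Reagents that add atoms: dimethyl sulfate, COS(=O)(=O)OC
Why: Williamson O-methylation, in which the 4-hydroxyl, the only one not hydrogen-bonded to the ester and the most acidic (para to the ester), should be alkylated selectively by one equivalent of reagent under a mild carbonate base.

**Step 2**
Reactants: 2 methyl 2,6-dihydroxy-4-methoxybenzoate (two molecules per bridge, used in excess); 3 formaldehyde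
Product: 4 dimethyl 3,3'-methylenebis(2,6-dihydroxy-4-methoxybenzoate)
Conditions: 37% aq CH2O (0.35 equiv), 1 M aq NaOH (1.1 equiv), MeOH, 0 °C → rt; then 1 M HCl
Reagents that add atoms: none
Why: Formaldehyde coupling of phenols (hydroxymethylation of the phenolate at C3, the only kind of free ring carbon, loss of hydroxide to an ortho-quinone methide and Michael addition of a second phenolate), the standard way to methylene-bridged acylphloroglucinols, with the excess of 2 over formaldehyde expected to hold the reaction at the dimer.

**Step 3**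
Reactants: 4 dimethyl 3,3'-methylenebis(2,6-dihydroxy-4-methoxybenzoate)
Product: 5 dimethyl 3,3'-methylenebis[2,6-bis(benzyloxy)-4-methoxybenzoate]
Conditions: BnBr (6 equiv), K2CO3 (8 equiv), DMF, 60 °C
Reagents that add atoms: benzyl bromide, BrCc1ccccc1
Why: Williamson etherification, in which carbonate in warm DMF should break the hydrogen bonds to the ester and benzylate all four phenols, giving ethers that withstand the strong bases ahead and leave together in the last step.

**Step 4**
Reactants: 5 dimethyl 3,3'-methylenebis[2,6-bis(benzyloxy)-4-methoxybenzoate]; 6 heptane-2,4,6-trione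
Product: 8 bis[2,4-bis(benzyloxy)-6-methoxy-3-(3,5,7-trioxooctanoyl)phenyl]methane, via trilithium trienolate of heptane-2,4,6-trione 7 (not isolated)
Conditions: 6 (4.4 equiv), LiN(iPr)2 (13.5 equiv), THF, 0 °C; then 5, 0 °C → rt; cold 1 M HCl; crude 8 used at once
Reagents that add atoms: none
Why: Claisen condensation of a polyketone polyanion with an aryl ester, in which the terminal carbanion of the trianion (formed last, most nucleophilic) should attack each ester carbonyl with loss of methoxide while a second equivalent of trianion takes up the acidic proton of each new arm; 2,6-dialkoxybenzoates are known to accept unhindered lithium carbanions.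

**Step 5**
Reactants: 8 bis[2,4-bis(benzyloxy)-6-methoxy-3-(3,5,7-trioxooctanoyl)phenyl]methane
Product: 9 bis[2,4-bis(benzyloxy)-3-(2,4-dihydroxy-6-methylbenzoyl)-6-methoxyphenyl]methane
Conditions: 1 M aq KOH, THF, rt, argon; then 1 M HCl, 0 °C
Reagents that add atoms: none
Why: In aqueous KOH each arm is a polyenolate whose C2 carbanion (between the aryl ketone C1 and C3) adds to the C7 methyl ketone; the aldolate loses one water and the cyclohexenedione enolises twice to the resorcinol ring. The closest known reaction is the base-induced aldol cyclisation of 1-aryl-octane-1,3,5,7-tetraones to 2,4-dihydroxy-6-methylbenzophenones, the laboratory copy of orsellinate-type polyketide folding. Each ring B closes as a 6-(enolendo)-exo-trig aldol through C2 to C7, and the two arms react independently, so two rings and two C–C bonds should form in one flask. No stereocentre is created. The step needs regioselectivity among the folding modes: attack of C6 on C1 is shut off because the aryl ketone lies between two benzyloxy groups on an electron-rich ring, and attack of C8 on C3 is disfavoured because in strong base the internal methylenes, not the terminal methyl, carry the charge. Ring A has no free phenol and no enolisable site, so the ethers and the diarylmethane bridge should pass unchanged.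

**Step 6**
Reactants: 9 bis[2,4-bis(benzyloxy)-3-(2,4-dihydroxy-6-methylbenzoyl)-6-methoxyphenyl]methane
Product: 10 bis{2,4-bis(benzyloxy)-3-[4-(benzyloxy)-2-hydroxy-6-methylbenzoyl]-6-methoxyphenyl}methane
Conditions: BnBr (2.2 equiv), K2CO3 (2.5 equiv), acetone, rt
Reagents that add atoms: benzyl bromide, BrCc1ccccc1
Why: Williamson etherification under weak base, in which the 4-hydroxyl of each ring B (para to the ketone, not hydrogen-bonded, more acidic) should react while the 2-hydroxyl stays locked in its hydrogen bond to the carbonyl.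

**Step 7**
Reactants: 10 bis{2,4-bis(benzyloxy)-3-[4-(benzyloxy)-2-hydroxy-6-methylbenzoyl]-6-methoxyphenyl}methane
Product: 11 bis{2,4-bis(benzyloxy)-3-[4-(benzyloxy)-2-methoxy-6-methylbenzoyl]-6-methoxyphenyl}methane
Conditions: MeI (10 equiv), K2CO3 (6 equiv), DMF, 40 °C
Reagents that add atoms: methyl iodide, CI
Why: Williamson O-methylation of the chelated ortho phenols, routine for 2-hydroxybenzophenones in a polar solvent with excess methyl iodide, with the mild temperature chosen to keep the phenolate from displacing an ortho benzyloxy group of ring A (xanthone closure).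

**Step 8**
Reactants: 11 bis{2,4-bis(benzyloxy)-3-[4-(benzyloxy)-2-methoxy-6-methylbenzoyl]-6-methoxyphenyl}methane
Product: 12 digriseophene A, bis[2,4-dihydroxy-3-(4-hydroxy-2-methoxy-6-methylbenzoyl)-6-methoxyphenyl]methane
Conditions: H2 (1 atm), Pd/C, EtOAc/MeOH, rt
Reagents that add atoms: none
Why: Catalytic hydrogenolysis of six aryl benzyl ethers, in which the methyl ethers are inert and the two diaryl ketones (four ortho substituents each) and the diarylmethane CH2 have no benzylic C–O single bond and should survive if the reaction is stopped when hydrogen uptake ends.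

**Compound list**
1 | methyl 2,4,6-trihydroxybenzoate | COC(=O)c1c(O)cc(O)cc1O | starting material
2 | methyl 2,6-dihydroxy-4-methoxybenzoate | COC(=O)c1c(O)cc(OC)cc1O | intermediate
3 | formaldehyde | C=O | starting material
4 | dimethyl 3,3'-methylenebis(2,6-dihydroxy-4-methoxybenzoate) | COc1cc(O)c(C(=O)OC)c(O)c1Cc1c(OC)cc(O)c(C(=O)OC)c1O | intermediate
5 | dimethyl 3,3'-methylenebis[2,6-bis(benzyloxy)-4-methoxybenzoate] | COc1cc(OCc2ccccc2)c(C(=O)OC)c(OCc2ccccc2)c1Cc1c(OC)cc(OCc2ccccc2)c(C(=O)OC)c1OCc1ccccc1 | intermediate
6 | heptane-2,4,6-trione | CC(=O)CC(=O)CC(C)=O | starting material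
7 | trilithium trienolate of heptane-2,4,6-trione | [Li+].[Li+].[Li+].C=C([O-])C=C([O-])C=C(C)[O-] | intermediate
8 | bis[2,4-bis(benzyloxy)-6-methoxy-3-(3,5,7-trioxooctanoyl)phenyl]methane | COc1cc(OCc2ccccc2)c(C(=O)CC(=O)CC(=O)CC(C)=O)c(OCc2ccccc2)c1Cc1c(OC)cc(OCc2ccccc2)c(C(=O)CC(=O)CC(=O)CC(C)=O)c1OCc1ccccc1 | intermediate
9 | bis[2,4-bis(benzyloxy)-3-(2,4-dihydroxy-6-methylbenzoyl)-6-methoxyphenyl]methane | COc1cc(OCc2ccccc2)c(C(=O)c2c(C)cc(O)cc2O)c(OCc2ccccc2)c1Cc1c(OC)cc(OCc2ccccc2)c(C(=O)c2c(C)cc(O)cc2O)c1OCc1ccccc1 | intermediate
10 | bis{2,4-bis(benzyloxy)-3-[4-(benzyloxy)-2-hydroxy-6-methylbenzoyl]-6-methoxyphenyl}methane | COc1cc(OCc2ccccc2)c(C(=O)c2c(C)cc(OCc3ccccc3)cc2O)c(OCc2ccccc2)c1Cc1c(OC)cc(OCc2ccccc2)c(C(=O)c2c(C)cc(OCc3ccccc3)cc2O)c1OCc1ccccc1 | intermediate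
11 | bis{2,4-bis(benzyloxy)-3-[4-(benzyloxy)-2-methoxy-6-methylbenzoyl]-6-methoxyphenyl}methane | COc1cc(OCc2ccccc2)c(C(=O)c2c(C)cc(OCc3ccccc3)cc2OC)c(OCc2ccccc2)c1Cc1c(OC)cc(OCc2ccccc2)c(C(=O)c2c(C)cc(OCc3ccccc3)cc2OC)c1OCc1ccccc1 | intermediate
12 | digriseophene A, bis[2,4-dihydroxy-3-(4-hydroxy-2-methoxy-6-methylbenzoyl)-6-methoxyphenyl]methane | COc1cc(O)c(C(=O)c2c(C)cc(O)cc2OC)c(O)c1Cc1c(OC)cc(O)c(C(=O)c2c(C)cc(O)cc2OC)c1O | target

**Totals**
Total step count: 8. Longest linear sequence: 8 steps (1 to 12).

**Steps most likely to fail**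

Step 4. Once the first ester has reacted, the new arm is itself a polyanion. It may take protons from unreacted trianion or drag the molecule out of solution as an aggregated polylithium salt, so the second ester stays unacylated. On acidic work-up the open-chain polyketone may also close to pyranones or hemiketals. The fallback sets out from 5 and uses a monoanion and a masked chain. 2,6-Dimethyl-4H-pyran-4-one is deprotonated at one methyl group (LiN(SiMe3)2, THF, −78 °C) to 2-(lithiomethyl)-6-methyl-4H-pyran-4-one F1. Both ester groups of 5 acylate F1 (two equivalents per ester, the second taking up the acidic proton of the product) to give bis{2,4-bis(benzyloxy)-6-methoxy-3-[(6-methyl-4-oxo-4H-pyran-2-yl)acetyl]phenyl}methane F2. F2 is a neutral bis-pyranone that can be chromatographed and stores each triketone unit in its cyclic dehydrated form. Hydroxide (Ba(OH)2 or KOH, aqueous MeOH) should open both pyranone rings by conjugate addition and ring cleavage to 8, where the route is rejoined; in the same alkaline medium 8 goes on as in step 5.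

Step 5. The chains may fold along another path (terminal methyl C8 onto C3, or C6 onto C1), hydroxide may cleave them by retro-Claisen reaction, or only one arm may close, giving mixtures. The fallback leaves the polyketone and builds ring B by cycloaddition, setting out from 5. CH3C≡CLi with BF3·OEt2 (THF, −78 °C) should convert both esters into ynones, giving bis[2,4-bis(benzyloxy)-3-(but-2-ynoyl)-6-methoxyphenyl]methane F3. Diels–Alder reaction with 1,1-dimethoxy-3-(trimethylsilyloxy)buta-1,3-diene (toluene, 110 °C) joins the nucleophilic CH2 end of the diene to the methyl-bearing alkyne carbon. Loss of methanol then aromatises the adduct to bis{2,4-bis(benzyloxy)-6-methoxy-3-[2-methoxy-6-methyl-4-(trimethylsilyloxy)benzoyl]phenyl}methane F4. Dilute HCl in THF desilylates F4 to bis[2,4-bis(benzyloxy)-3-(4-hydroxy-2-methoxy-6-methylbenzoyl)-6-methoxyphenyl]methane F5. F5 already has the ring B pattern of the target and is hydrogenolysed under the conditions of step 8 to 12, where the route is rejoined.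

Step 2. The dimer keeps one free nucleophilic carbon on each ring, so condensation may run on to trimers and higher oligomers, and free formaldehyde may hydroxymethylate the product. The fallback sets out from 2 and blocks that position before coupling. One equivalent of N-bromosuccinimide (MeCN, 0 °C) should give methyl 3-bromo-2,6-dihydroxy-4-methoxybenzoate F6. Its single free ring position can form only the dimer with formaldehyde and aqueous NaOH, dimethyl 3,3'-methylenebis(5-bromo-2,6-dihydroxy-4-methoxybenzoate) F7. Hydrogenolysis of both C–Br bonds (H2, Pd/C, CH3CO2Na, MeOH) returns 4, where the route is rejoined.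

**Further compounds**
F1 | step 4 | 2-(lithiomethyl)-6-methyl-4H-pyran-4-one | [Li]Cc1cc(=O)cc(C)o1
F2 | step 4 | bis{2,4-bis(benzyloxy)-6-methoxy-3-[(6-methyl-4-oxo-4H-pyran-2-yl)acetyl]phenyl}methane | COc1cc(OCc2ccccc2)c(C(=O)Cc2cc(=O)cc(C)o2)c(OCc2ccccc2)c1Cc1c(OC)cc(OCc2ccccc2)c(C(=O)Cc2cc(=O)cc(C)o2)c1OCc1ccccc1
F3 | step 5 | bis[2,4-bis(benzyloxy)-3-(but-2-ynoyl)-6-methoxyphenyl]methane | COc1cc(OCc2ccccc2)c(C(=O)C#CC)c(OCc2ccccc2)c1Cc1c(OC)cc(OCc2ccccc2)c(C(=O)C#CC)c1OCc1ccccc1
F4 | step 5 | bis{2,4-bis(benzyloxy)-6-methoxy-3-[2-methoxy-6-methyl-4-(trimethylsilyloxy)benzoyl]phenyl}methane | COc1cc(OCc2ccccc2)c(C(=O)c2c(C)cc(O[Si](C)(C)C)cc2OC)c(OCc2ccccc2)c1Cc1c(OC)cc(OCc2ccccc2)c(C(=O)c2c(C)cc(O[Si](C)(C)C)cc2OC)c1OCc1ccccc1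
F5 | step 5 | bis[2,4-bis(benzyloxy)-3-(4-hydroxy-2-methoxy-6-methylbenzoyl)-6-methoxyphenyl]methane | COc1cc(OCc2ccccc2)c(C(=O)c2c(C)cc(O)cc2OC)c(OCc2ccccc2)c1Cc1c(OC)cc(OCc2ccccc2)c(C(=O)c2c(C)cc(O)cc2OC)c1OCc1ccccc1
F6 | step 2 | methyl 3-bromo-2,6-dihydroxy-4-methoxybenzoate | COC(=O)c1c(O)cc(OC)c(Br)c1O
F7 | step 2 | dimethyl 3,3'-methylenebis(5-bromo-2,6-dihydroxy-4-methoxybenzoate) | COc1c(Br)c(O)c(C(=O)OC)c(O)c1Cc1c(OC)c(Br)c(O)c(C(=O)OC)c1O
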